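**Retrosynthetic overview**
- The strategy rests on the single diaryl ether oxygen that links C-4 of the para-phenylene ring B to C-1 of the 2-hydroxy-5-alkylphenyl ring C. Rings B and C are the 4-hydroxyphenyl rings of two identical 3,4'-dihydroxybibenzyl (lunularin) units, joined from the phenol O of one to the carbon ortho to the OH of the other.
- Disconnection 1: that O–C(ortho) bond, formed by anodic dehydrodimerisation of a 3',5'-dibromolunularin 3-O-pivalate, then zinc rearomatisation, hydrodebromination and deacylation.
- Disconnection 2: the CH2–CH2 bridge of the C14 half, formed by Wittig olefination of 3-formylphenyl pivalate with a 4-benzyloxybenzyl phosphonium salt and hydrogenation.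
- No ring is constructed; all four benzene rings are bought. The bridge is made first (steps 3 and 4) and the ether union second (step 6).

Key step: step 6

Remark on the chemistry: the target has no stereocentre. Ring A and ring D are the two 3-hydroxyphenyl rings, ring B is the para-phenylene ring, and ring C is the 1,2,4-trisubstituted ring. The alkene of 6 and the sp3 carbon of 10 are carried without control because both are erased in the following step.

**Step 1**
Reactants: 1 3-hydroxybenzaldehyde
Product: 2 3-formylphenyl pivalate
Conditions: PivCl, Et3N, DMAP (cat.), CH2Cl2, 0 °C to rt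
Reagents that add atoms: pivaloyl chloride CC(C)(C)C(=O)Cl
Why: Phenol O-acylation by an acid chloride under amine base with nucleophilic catalysis is routine, and the bulky electron-withdrawing ester should later keep this ring inert to bromination and to anodic oxidation.

**Step 2**
Reactants: 3 4-benzyloxybenzyl chloride
Product: 4 (4-benzyloxybenzyl)triphenylphosphonium chloride
Conditions: PPh3, toluene, reflux
Reagents that add atoms: triphenylphosphine c1ccc(cc1)P(c1ccccc1)c1ccccc1
Why: SN2 quaternisation of triphenylphosphine by an activated benzylic chloride should give the salt, which precipitates from toluene.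

**Step 3**
Reactants: 2 3-formylphenyl pivalate; 4 (4-benzyloxybenzyl)triphenylphosphonium chloride
Product: 6 3-pivaloyloxy-4'-benzyloxystilbene (E/Z mixture), via 4-benzyloxybenzylidene(triphenyl)phosphorane 5 (not isolated)
Conditions: K2CO3, 18-crown-6 (cat.), CH2Cl2, reflux
Reagents that add atoms: none
Why: Wittig olefination of an aromatic aldehyde by a semi-stabilised benzylic ylide generated with solid carbonate under crown-ether catalysis should proceed without touching the aryl ester; the alkene geometry is irrelevant because the double bond is saturated next.

**Step 4**
Reactants: 6 3-pivaloyloxy-4'-benzyloxystilbene (E/Z mixture)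
Product: 8 lunularin 3-O-pivalate, via 3-pivaloyloxy-4'-benzyloxybibenzyl 7 (not isolated)
Conditions: H2 (1 atm), 10% Pd/C, EtOAc/EtOH, rt
Reagents that add atoms: none
Why: Heterogeneous catalytic hydrogenation first saturates the stilbene and then hydrogenolyses the benzyl ether, which should free only the 4'-phenol while the pivalate is inert under neutral conditions.

**Step 5**
Reactants: 8 lunularin 3-O-pivalate
Product: 9 3',5'-dibromolunularin 3-O-pivalate
Conditions: NBS (2.05 equiv), MeCN, 0 °C to rt, dark
Reagents that add atoms: N-bromosuccinimide O=C1CCC(=O)N1Br
Why: Electrophilic aromatic bromination should occur only on the free phenol ring, whose para position is blocked so that both ortho carbons are substituted, while the acyloxy ring is far less reactive and ionic conditions in the dark spare the benzylic CH2 groups.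

**Step 6**
Reactants: 9 3',5'-dibromolunularin 3-O-pivalate (two molecules)
Product: 10 6-aryloxy-2,6-dibromocyclohexa-2,4-dienone dimer (racemic at C-6; freed from electrolyte and used crude)
Conditions: constant current 10 mA, glassy-carbon anode, Pt cathode, undivided cell, LiClO4 (0.1 molar), MeOH, rt, about 1 faraday per mole of 9
Reagents that add atoms: none
Why: Anodic two-electron oxidation of the 2,6-dibromophenol ring of one molecule of 9 (through its phenoxyl radical) gives a phenoxonium-type species whose bromine-bearing ortho carbon is attacked by the phenol oxygen of a second molecule of 9; that carbon has no hydrogen to lose, so the adduct is held as the 6-aryloxy-6-bromo-2,4-dienone 10, and the two released protons are discharged as H2 at the cathode. The closest known reaction type is the anodic oxidation of 2,6-dihalo-4-alkylphenols such as 3,5-dibromotyrosine derivatives in methanolic LiClO4, which after zinc reduction gives isodityrosine-type diaryl ethers, and 9 belongs to that substrate class. The step forms only the diaryl ether C–O bond between the phenol oxygen of the future ring B and C-6 of the future ring C, and no ring is closed. The one new stereocentre, the sp3 carbon bearing Br and OAr, has no controlling element, should form as a racemate and is erased on rearomatisation in step 7. The step needs O–C(ortho) coupling of the brominated ring alone, not C–C coupling, methanol capture at the para carbon, spirocyclisation or oxidation of the other ring: the two ortho bromines disfavour C–C coupling and steer the oxygen nucleophile to the halogenated carbon, the ethylene chain blocks the para position, and the pivaloyloxy ring is too electron-poor to be oxidised at this potential or to act as an internal nucleophile. Because the product is a dienone and not a phenol it is shielded from further coupling, and ending the electrolysis near one faraday per mole of 9 should limit over-oxidation.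

**Step 7**
Reactants: 10 6-aryloxy-2,6-dibromocyclohexa-2,4-dienone dimer
Product: 11 tribromo perrottetin E bis-pivalate
Conditions: Zn dust, AcOH, THF, 0 °C to rt
Reagents that add atoms: none
Why: Zinc reduction of the alpha-bromo ketone unit should expel bromide from the sp3 carbon to give a zinc dienolate that is the phenoxide of the rearomatised ring and is protonated by acetic acid; aromatisation drives the step, and the aryl C–Br bonds, the diaryl ether and the pivalates are inert.

**Step 8**
Reactants: 11 tribromo perrottetin E bis-pivalate
Product: 12 perrottetin E bis-pivalate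
Conditions: H2 (1 atm), 10% Pd/C, Et3N, EtOAc, rt
Reagents that add atoms: none
Why: Palladium-catalysed hydrodehalogenation with an amine as HBr scavenger should cleave the three aryl C–Br bonds without affecting the diaryl ether, the saturated bridges or the esters.

**Step 9**
Reactants: 12 perrottetin E bis-pivalate
Product: 13 Perrottetin E
Conditions: NaOMe (4 equiv), MeOH, rt, argon; then dilute aq. HCl
Reagents that add atoms: none
Why: Base-mediated transesterification should work because methoxide adds to the aryl ester carbonyl and the phenoxide is a good leaving group, releasing both 3-hydroxyphenyl rings as methyl pivalate is formed; no other base-labile group is present.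

**Compound list**
1 | 3-hydroxybenzaldehyde | O=Cc1cccc(O)c1 | starting material
2 | 3-formylphenyl pivalate | CC(C)(C)C(=O)Oc1cccc(C=O)c1 | intermediate
3 | 4-benzyloxybenzyl chloride | ClCc1ccc(OCc2ccccc2)cc1 | starting material
4 | (4-benzyloxybenzyl)triphenylphosphonium chloride | [Cl-].c1ccc(cc1)[P+](Cc1ccc(OCc2ccccc2)cc1)(c1ccccc1)c1ccccc1 | intermediate
5 | 4-benzyloxybenzylidene(triphenyl)phosphorane (ylide, not isolated) | c1ccc(cc1)P(=Cc1ccc(OCc2ccccc2)cc1)(c1ccccc1)c1ccccc1 | intermediate
6 | 3-pivaloyloxy-4'-benzyloxystilbene, 3-[2-(4-benzyloxyphenyl)ethenyl]phenyl pivalate (E/Z mixture) | CC(C)(C)C(=O)Oc1cccc(C=Cc2ccc(OCc3ccccc3)cc2)c1 | intermediate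
7 | 3-pivaloyloxy-4'-benzyloxybibenzyl, 3-[2-(4-benzyloxyphenyl)ethyl]phenyl pivalate (not isolated) | CC(C)(C)C(=O)Oc1cccc(CCc2ccc(OCc3ccccc3)cc2)c1 | intermediate
8 | lunularin 3-O-pivalate, 3-[2-(4-hydroxyphenyl)ethyl]phenyl pivalate | CC(C)(C)C(=O)Oc1cccc(CCc2ccc(O)cc2)c1 | intermediate
9 | 3',5'-dibromolunularin 3-O-pivalate, 3-[2-(3,5-dibromo-4-hydroxyphenyl)ethyl]phenyl pivalate | CC(C)(C)C(=O)Oc1cccc(CCc2cc(Br)c(O)c(Br)c2)c1 | intermediate
10 | 2,6-dibromo-6-[2,6-dibromo-4-(3-pivaloyloxyphenethyl)phenoxy]-4-(3-pivaloyloxyphenethyl)cyclohexa-2,4-dien-1-one (racemic at C-6, crude) | CC(C)(C)C(=O)Oc1cccc(CCC2=CC(Br)(Oc3c(Br)cc(CCc4cccc(OC(=O)C(C)(C)C)c4)cc3Br)C(=O)C(Br)=C2)c1 | intermediate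
11 | tribromo perrottetin E bis-pivalate (ring B 3,5-dibromo; ring C bromo ortho to the free OH) | CC(C)(C)C(=O)Oc1cccc(CCc2cc(Br)c(Oc3cc(CCc4cccc(OC(=O)C(C)(C)C)c4)cc(Br)c3O)c(Br)c2)c1 | intermediate
12 | perrottetin E bis-pivalate (both 3-hydroxyphenyl oxygens acylated, ring C OH free) | CC(C)(C)C(=O)Oc1cccc(CCc2ccc(Oc3cc(CCc4cccc(OC(=O)C(C)(C)C)c4)ccc3O)cc2)c1 | intermediate
13 | Perrottetin E | Oc1cccc(CCc2ccc(Oc3cc(CCc4cccc(O)c4)ccc3O)cc2)c1 | target

**Step count**
Total: 9 steps. Longest linear sequence: 8 steps (from 1 through steps 1, 3 to 9, or from 3 through steps 2 to 9).

**Steps most likely to fail**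

Step 6. The oxidised ring may be intercepted by methanol at the para carbon or couple through carbon, the anode may passivate, and the charge may be spent on over-oxidation, so that little dimer forms. The fallback makes the same O–C(ortho) bond by copper catalysis instead of oxidation. It sets out from 8: one ortho position is brominated (NBS 1.0 equiv, i-Pr2NH cat., CH2Cl2, 0 °C) to give 3'-bromolunularin 3-O-pivalate F1, and the phenol is benzylated (BnBr, K2CO3, acetone, reflux) to give 3'-bromo-4'-O-benzyllunularin 3-O-pivalate F2. Ullmann-type coupling of F2 with a second molecule of 8 (CuI cat., N,N-dimethylglycine, Cs2CO3, dioxane, 90 °C; the hindered pivalates are expected to tolerate carbonate in an aprotic solvent) should give O-benzyl perrottetin E bis-pivalate F3. Hydrogenolysis of the benzyl ether (H2, Pd/C, EtOAc/EtOH) rejoins the route at 12, bypassing 9, 10 and 11.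

Step 7. On electron transfer the dienolate may expel the 2,6-dibromophenoxide instead of bromide, which fragments the dimer back to 9, or aryl C–Br bonds may be partly reduced so that a mixture of bromination patterns results. The fallback replaces the dissolving-metal reduction by hydrogenolysis and sets out from crude 10. Under H2 and Pd/C with Et3N in EtOAc, the activated sp3 C–Br bond should be cleaved first, which rearomatises ring C, and the three aryl C–Br bonds follow in the same flask. The route is rejoined at 12 without passing through 11, and unreacted 9 in the crude mixture is returned as recyclable 8.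

Step 3. Ylide formation under the weak carbonate base may be incomplete, or the aryl ester may lose its acyl group on prolonged heating. The fallback postpones acylation until after the olefination so that a strong base can be used; it sets out from 1 and 4. Treating 4 and unprotected 1 with KOtBu (2.2 equiv) in THF at 0 °C to rt should give 3-hydroxy-4'-benzyloxystilbene F4, since the meta phenoxide is not conjugated with the aldehyde. Pivaloylation of F4 (PivCl, Et3N, DMAP cat., CH2Cl2) rejoins the route at 6.

**Further compounds**
F1 | step 6 | 3'-bromolunularin 3-O-pivalate, 3-[2-(3-bromo-4-hydroxyphenyl)ethyl]phenyl pivalate | CC(C)(C)C(=O)Oc1cccc(CCc2ccc(O)c(Br)c2)c1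
F2 | step 6 | 3'-bromo-4'-O-benzyllunularin 3-O-pivalate, 3-[2-(4-benzyloxy-3-bromophenyl)ethyl]phenyl pivalate | CC(C)(C)C(=O)Oc1cccc(CCc2ccc(OCc3ccccc3)c(Br)c2)c1
F3 | step 6 | O-benzyl perrottetin E bis-pivalate (ring C oxygen benzylated) | CC(C)(C)C(=O)Oc1cccc(CCc2ccc(Oc3cc(CCc4cccc(OC(=O)C(C)(C)C)c4)ccc3OCc5ccccc5)cc2)c1
F0 | step 7 | none | none
F4 | step 3 | 3-hydroxy-4'-benzyloxystilbene (E/Z mixture) | Oc1cccc(C=Cc2ccc(OCc3ccccc3)cc2)c1
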